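Choose blue, the hottest recipe, and reckon its yield from a flow of gas rather than from a rate constant.

| setting | Thursday's | Saturday's | green | teal | blue | grey |
|---|---|---|---|---|---|---|
| left-handed substrate | 0.70 M | 1.1 M | 0.50 M | 0.50 M | 0.50 M | 0.50 M |
| right-handed substrate | 0.70 M | 1.1 M | 0.50 M | 0.50 M | 0.50 M | 0.50 M |
| gas | 43 mM (held) | 43 mM (held) | 43 mM (held) | 43 mM (held) | 43 mM (held) | 43 mM (held) |
| racemization catalyst | 4.1 mol% | 4.1 mol% | 4.1 mol% | 4.1 mol% | 4.1 mol% | 4.1 mol% |
| impurity | 13 mM | 13 mM | 13 mM | 13 mM | 13 mM | 13 mM |
| temperature | 32 °C | 82 °C | 70 °C | 40 °C | 100 °C | 10 °C |
| remark | run made earlier | run made earlier |  |  |  |  |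
| time |  |  | 6.0 min | 6.0 min | 6.0 min | 6.0 min |

| run | time / min | left-handed product / % | left-handed substrate / % |
|---|---|---|---|
| Thursday's | 3.00 | 4.4 | 47.8 |
| Thursday's | 8.00 | 6.6 | 40.8 |
| Thursday's | 15.0 | 15.6 | 35.0 |
| Thursday's | 25.0 | 23.0 | 30.0 |
| Thursday's | 40.0 | 32.3 | 18.8 |
| Thursday's | 50.0 | 35.7 | 17.7 |
| Saturday's | 0.667 | 3.4 | 48.0 |
| Saturday's | 1.33 | 5.5 | 46.2 |
| Saturday's | 2.00 | 7.1 | 43.1 |
| Saturday's | 3.00 | 11.2 | 42.5 |
| Saturday's | 4.00 | 14.0 | 40.3 |

(readings scatter by 1 percentage point)

- coupling partner is single-handed; left-handed substrate and right-handed substrate are mirror images of each other, charged as a racemate, each of them at the stated concentration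
- at the start none of the gas is in solution
- the handed part of coupling partner does not stay in what it makes, so the products of the two hands are mirror images too

- the flask that comes out highest in amount of left-handed product, in percent of the left-handed substrate and right-handed substrate together charged, or "all alike" when all lie within 1.5 percentage points (green / teal / blue / grey / all alike)
- left-handed product at the end, in percent of the left-handed substrate and right-handed substrate together charged, green
- left-handed product at the end, in percent of the left-handed substrate and right-handed substrate together charged, teal
- left-handed product at the end, in percent of the left-handed substrate and right-handed substrate together charged, blue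
- left-handed product at the end, in percent of the left-handed substrate and right-handed substrate together charged, grey

Start from Saturday's last line. Left-handed product stands at 14.0% of the charge, which is 308 mM, more than the 43 mM of gas that solution holds. So take the coupling partner to be fed by the gas during the run, not drawn from a stock.

Now read the two tables at both ends of temperature. On Thursday, left-handed product forms at 12.9 mM/min up to 25.0 min and at 7.11 mM/min from there to 50.0 min, while left-handed substrate sinks. Read that as the cold end, pseudo-first-order in substrate, the rate sinking as the substrate does. On Saturday it forms at 78.1 mM/min up to 2.00 min and 75.9 mM/min after, level within the scatter, though the substrate has fallen little there, so this reading is weak.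

Take Saturday as the hot end, with gas uptake as the rate-limiting step, and join the ends by letting each flask follow the lower of the two rates. Define F, the left-handed share of the gas flow, as the left-handed product made per litre per minute, as read from Saturday's run: 77.0 mM/min. F is a rate per litre, so in percent it counts for more on a smaller charge. Blue is hotter than Saturday's run, and I take it to stay at the hot end, so over 6.0 min on its 1.00 M my own reckoning gives 46.2%.

The forecast also picks blue, but with 15.4% for green, 7.5% for teal, 28% for blue and 2.9% for grey, its blue lying below my figure. Its grounds: “Product formation looks first order in left-handed substrate”.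

The flasks give 33.1% for green, 10.9% for teal, 48.6% for blue and 0.982% for grey, so blue is highest.

    coupling partner + left-handed substrate → left-handed product (k = 1.42 /M/min, Ea = 69.0 kJ/mol)
    coupling partner + right-handed substrate → right-handed product (k = 0.723 /M/min, Ea = 49.0 kJ/mol)
    left-handed substrate + racemization catalyst ⇌ right-handed substrate + racemization catalyst, rate k3*[racemization catalyst]*[left-handed substrate] forward; the back reaction follows from the equilibrium constant (k = 1.94 /M/min, Ea = 72.0 kJ/mol)
    racemization catalyst + impurity → spent catalyst A (k = 590 /M/min, Ea = 36.0 kJ/mol)
    2 racemization catalyst → spent catalyst B (k = 0.496 /M/min, Ea = 64.0 kJ/mol)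
    gas ⇌ coupling partner, rate k6*(csat - [coupling partner]) (kL = 2.37 /min)
    (constants at 40 °C)

In blue at 2.96 min the coupling partner is made 1.00 times as fast as it is used up, and at 6.00 min it stands at 0.00420 M, less than the saturation of 43 mM. In blue the path to left-handed product has 51% of its turnover behind it at 3.00 min, half of the time. Carried over, F gives 46.2% against the 48.6% of blue. For blue read at 1.5 min, F gives 11.6%, and that flask holds 12.5%.

All runs were computed for substances that don't exist; the scatter is artificial.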